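Remark: locants C1–C15 are those of the target (germacranolide numbering) in every intermediate, TBS is tert-butyldimethylsilyl and TBDPS is tert-butyldiphenylsilyl; C1 is carried as a trimethylsilyl alkene until the diene has been built and C15 is carried as a dioxolane, because an alkenyl iodide would not survive the organolithium and palladium steps that precede the ring closure.

## Analysis of the target

The target is a germacranolide: a ten-membered carbocycle C1–C10 fused through C6 and C7 to an α-methylene-γ-butyrolactone (O–C6, C7–C11(=C13H2)–C12=O). Both ring alkenes, C1=C10 and C4=C5, are trisubstituted and cis with respect to the ring bonds (C2 cis to C9, C3 cis to C6). Each carries an oxidised one-carbon branch: the acetoxymethyl group C14 on C10 and the formyl group C15 on C4. The three stereocentres are contiguous, C6 (R), C7 (R) and C8 (S): H6 and H7 are trans, the oxygens on C6 and C8 lie on one face of the ring and C11 on the other, which in the open chain is an all-syn O6/C11/O8 triad. C8 carries a 2-(hydroxymethyl)acrylate ester. Nearly every functional group is an electrophile or is base-labile: the methylene lactone, the acrylate and the enal are Michael acceptors, the acetate and the C8 ester can migrate, and a free C8 hydroxyl can translactonise onto C12. The synthesis is hard because a strained ten-membered ring with two geometrically defined trisubstituted alkenes must be closed while three stereocentres and three differently oxidised positions (C8, C14, C15) stay distinguishable. The strategy rests on the C1–C2 bond: C1 is the sp2 end of the C1=C10 alkene and C2–C3 is a saturated bridge to C4, i.e. a hydroborated vinyl group on C4, so an alkenyl iodide at C1 and a terminal C2=C3 alkene are all the ring closure needs.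

## Retrosynthetic reasoning

The last operation frees the C15 aldehyde and the side-chain hydroxyl. In 35 the enal is a dioxolane and the side-chain alcohol a silyl ether; both fall to dilute acid, which leaves the esters, the acetate and the methylene lactone alone. So 36 comes from 35 in one hydrolysis.

The C8–O acyl bond of 35 is cut next, giving alcohol 31 and acid 34 (from 32 through 33). The acrylate is attached this late because it would survive neither a borane nor a lactone enolate. The forward step must acylate a hindered secondary alcohol under neutral conditions.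

The C14 acetate of 31 is traced to diol 30, and 30 to the bis-silyl ether 29. Primary allylic against hindered secondary hydroxyl is a difference that a cold, weakly basic acetylation can exploit, so no extra protecting group is needed.

The C11=C13 bond of 29 is removed, leading to lactone 26. The methylene lactone would be reduced by a borane, so it must come after ring closure. It needs a lactone enolate, so it must come before the hydroxyls are freed.

The C1–C2 bond of 26 is the key disconnection and leads to the open-chain iodo-diene 24 through the borane 25. It is cut here because this is the only ring bond that joins an sp2 carbon to an unfunctionalised CH2–CH2 unit. The coupling leaves no activating group behind and cannot change the C1=C10 geometry. The forward reaction must hydroborate only the terminal alkene and then close a ten-membered ring in preference to oligomerisation.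

The dioxolane of 24 is traced to aldehyde 23 and the C1–I bond to the C1–Si bond of 22. Ipso-substitution of silicon by iodine goes with retention. It is placed at the stage where the diene is deactivated by its formyl group.

The C3–C4 bond of 22 is cut to the α-iodoenal 20 and stannane 21, the C4–I bond of 20 to enal 19, and the C4=C5 bond of 19 to aldehyde 17 and ylide 18. A stabilised ylide puts the C15 formyl group trans to C6. Iodine then enters the only remaining position on C4, cis to C6, and is replaced by the vinyl group with retention. The ring-cis geometry of C4=C5 thus follows from three stereochemically reliable events.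

Aldehyde 17 is taken back through alcohol 16 and bis-silyl ether 15 to carbinol 14, and the C8–O stereocentre to ketone 13. The forward reduction must deliver hydride to one face of a ketone flanked by a ring CH and an allylic CH2, under reagent control.

The C7–C8 bond of 13 is cut through dithiane 12 to the acyl-anion equivalent 7 and butenolide 9 (from 8). C6 comes from the chiral pool. Conjugate addition anti to the C6 substituent sets C7 trans to it, which is the trans ring fusion of the target.

The dithiane of 7 is traced to the acetal 5 and dithiol 6, and the C9–C10 bond of 5 (through 4) to alkynol 1 and Grignard reagent 2. Anti-carbomagnesiation through a magnesium chelate fixes the C1=C10 geometry on a small molecule: silicon, and later iodine, ends cis to C9.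

## Alternatives that were turned down

Alternative 1: The C8–C9 bond is disconnected and C9 is re-attached to C6, which contracts the ring to eight members with a vinyl group (C7=C8) on a C6 carbinol. In the forward direction the alkoxide of that carbinol undergoes an accelerated [1,3] shift of the allylic carbon C9 from C6 to C8 and gives the ten-membered dienone A1. In its favour, both ring-cis alkenes are inherited from an eight-membered ring made by dimerising isoprene, and there is no macrocyclisation and no dilution. In steps to the bare carbocycle it is clearly stronger than the chosen route. Against it, A1 is achiral and carries methyl groups at C4 and C10 and a single ketone. The C7 arm, the C8 oxygen, two different allylic oxidations (C14 to the alcohol level, C15 to the aldehyde level) and all three stereocentres, including the absolute configuration, would have to be introduced on a flexible medium ring prone to transannular reactions. The same alkoxide is also set up for a competing [3,3] shift through the vinyl group and the C10=C1 alkene. The chosen strategy gives up the short ring synthesis and in return installs every stereocentre and oxidation level before the ring exists.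

Alternative 2: The C6 carbonyl and the C1=C10 alkene are traced back to a C1–C6 σ-bond and to a C10–O bond of an epoxide spanning C10 and C14, so the ten-membered ring is hidden in a cis-fused bicyclo[4.4.0]decane. In the forward direction the C6 alkoxide pushes, C1–C6 breaks, C1=C10 forms and the epoxide opens, giving dienone A2 with a free C14 hydroxyl. In its favour, a fragmentation has no entropic penalty, the C1=C10 geometry is transferred stereospecifically from the antiperiplanar arrangement, and the C8 oxygen and the C14 hydroxyl are delivered with the ring. For making the ten-membered ring this is stronger than any macrocyclisation, the chosen one included. Against it, A2 still lacks the C7 acetic acid arm, the C6 stereocentre, the lactone and the C15 oxidation. The C7 enolate needed for the arm has the C8 silyloxy group in the β-position and can eliminate it. Reduction at C6 and allylic oxidation of the C4 methyl would have to be selective on a medium ring with several other allylic positions. The bicyclic substrate also needs stereocentres that the fragmentation destroys. The chosen strategy offers the reverse distribution of risk: stereocentres and alkene geometries are set in open-chain and five-membered-ring intermediates, and only protecting-group chemistry follows the ring closure.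

Alternative 3: The C4=C5 alkene is cut into a C5 aldehyde on the lactone and a C4 phosphorus ylide stabilised by the C15 formyl group. In the forward direction an intramolecular Wittig condensation closes the ring and gives A3, the target with its side-chain hydroxyl silylated. In its favour, it is the most convergent plan and forms the enal directly. A stabilised ylide places the formyl group trans to C6, which is exactly the ring-cis geometry required, so on alkene geometry it is as good as the chosen route, and it is stronger in the number of steps after ring closure. Against it, the ylide would have to be generated and heated in a molecule that already contains the methylene lactone, the acrylate and the allylic acetate, all of which accept phosphines and ylides. Formyl-stabilised ylides are sluggish, which is worse under the dilution a ten-membered ring needs. The C5 aldehyde sits next to the lactone oxygen and can epimerise or eliminate. A failure would cost the most advanced intermediate. The chosen strategy closes the ring on a fully protected, robust substrate by a coupling with no geometric ambiguity and pays for this with seven steps after the ring closure.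

Key step: step 16

## Route

Step 1
Reactants: 1 3-(trimethylsilyl)prop-2-yn-1-ol; 2 (1,3-dioxolan-2-ylmethyl)magnesium bromide
Product: 4 (E)-2-(1,3-dioxolan-2-ylmethyl)-3-(trimethylsilyl)prop-2-en-1-ol, via chelated alkenylmagnesium alkoxide 3 (not isolated)
Conditions: 2 (3 equiv), CuI (10 mol %), THF, 0 °C to rt; aq. NH4Cl
Reagents that add atoms: none
Why: Copper-catalysed anti-carbomagnesiation of a propargylic alcohol (Duboudin-type): the magnesium alkoxide delivers the alkyl group to C10 and holds magnesium on C1 cis to the CH2O arm in chelate 3, so protonolysis leaves silicon cis to the new C9 substituent; the silyl group stabilises the α-carbanion and fixes the regiochemistry.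

Step 2
Reactants: 4 (E)-2-(1,3-dioxolan-2-ylmethyl)-3-(trimethylsilyl)prop-2-en-1-ol
Product: 5 TBDPS ether of 4
Conditions: TBDPSCl, imidazole, DMF, rt
Reagents that add atoms: tert-butyl(chloro)diphenylsilane, CC(C)(C)[Si](Cl)(c1ccccc1)c1ccccc1
Why: Standard silylation of a primary allylic alcohol; TBDPS is chosen because it must outlast the later selective cleavage of a primary TBS ether.

Step 3
Reactants: 5 TBDPS ether of 4; 6 propane-1,3-dithiol
Product: 7 vinylsilane dithiane (C8–C10, C1, C14 fragment)
Conditions: BF3·OEt2, CH2Cl2, −20 to 0 °C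
Reagents that add atoms: none
Why: Lewis-acid transthioacetalisation turns the dioxolane directly into the 1,3-dithiane without releasing the isomerisation-prone β,γ-unsaturated aldehyde; vinylsilane and silyl ether tolerate BF3·OEt2 at low temperature.

Step 4
Reactants: 8 (S)-5-(hydroxymethyl)furan-2(5H)-one
Product: 9 (S)-5-(TBSO-methyl)furan-2(5H)-one
Conditions: TBSCl, imidazole, CH2Cl2, 0 °C to rt
Reagents that add atoms: tert-butyl(chloro)dimethylsilane, CC(C)(C)[Si](C)(C)Cl
Why: Standard silylation; a primary TBS ether can later be removed in the presence of a secondary TBS and a TBDPS ether.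

Step 5
Reactants: 7 vinylsilane dithiane; 9 (S)-5-(TBSO-methyl)furan-2(5H)-one
Product: 12 trans-lactone dithiane, via lithiated dithiane 10 (not isolated), via lithium lactone enolate 11 (not isolated)
Conditions: n-BuLi, THF, −30 °C; DMPU, then 9, −78 °C; aq. NH4Cl
Reagents that add atoms: none
Why: Corey–Seebach umpolung: the 2-lithio-1,3-dithiane 10 is a soft acyl-anion equivalent that adds 1,4 to the butenolide (DMPU suppresses 1,2-addition) from the face opposite the C6 CH2OTBS group, which sets C7 trans to C6; enolate 11 is protonated on work-up, and a vinylsilane, unlike an alkenyl iodide, survives n-BuLi.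

Step 6
Reactants: 12 trans-lactone dithiane
Product: 13 C8 ketone
Conditions: MeI, CaCO3, MeCN/H2O (9:1), 45 °C
Reagents that add atoms: water, O
Why: S-Alkylative hydrolysis of the dithiane under buffered, non-basic conditions unmasks the ketone without enolising the β,γ-unsaturated ketone into conjugation; the trans lactone is the thermodynamic C7 epimer in any case.

Step 7
Reactants: 13 C8 ketone
Product: 14 C8 alcohol (8S)
Conditions: (R)-Me-CBS [(R)-1-methyl-3,3-diphenyltetrahydro-1H,3H-pyrrolo[1,2-c][1,3,2]oxazaborole] (0.5 equiv), catecholborane, toluene, −78 to −40 °C; pH 7 buffer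
Reagents that add atoms: none
Why: Corey–Bakshi–Shibata reduction: the oxazaborolidine binds the ketone with the branched C7 flank as the large group and delivers hydride to the face that gives the 8S carbinol (O8 syn to O6 across C7), under reagent control against the substrate's own Felkin-type bias; borane conditions avoid a free alkoxide that could translactonise.

Step 8
Reactants: 14 C8 alcohol (8S)
Product: 15 bis-TBS ether
Conditions: TBSOTf, 2,6-lutidine, CH2Cl2, −78 to 0 °C
Reagents that add atoms: tert-butyldimethylsilyl trifluoromethanesulfonate, CC(C)(C)[Si](C)(C)OS(=O)(=O)C(F)(F)F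
Why: A silyl triflate with a hindered base silylates the hindered secondary hydroxyl without forming an alkoxide.

Step 9
Reactants: 15 bis-TBS ether
Product: 16 C5 primary alcohol
Conditions: HF·pyridine, pyridine, THF, 0 °C
Reagents that add atoms: none
Why: Buffered HF·pyridine cleaves the unhindered primary TBS ether much faster than the secondary TBS ether, the TBDPS ether or the vinylsilane.

Step 10
Reactants: 16 C5 primary alcohol
Product: 17 C5 aldehyde
Conditions: Dess–Martin periodinane, CH2Cl2, 0 °C to rt
Reagents that add atoms: none
Why: Dess–Martin oxidation under near-neutral conditions gives the α-acyloxy aldehyde without epimerising C6; the aldehyde is used at once.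

Step 11
Reactants: 17 C5 aldehyde; 18 (triphenylphosphoranylidene)acetaldehyde
Product: 19 (E)-enal
Conditions: 18 (1.2 equiv), toluene, 60 °C
Reagents that add atoms: none
Why: Wittig reaction of a formyl-stabilised ylide gives the (E)-enal, i.e. the C15 formyl group trans to C6, the geometry that C4=C5 keeps to the end.

Step 12
Reactants: 19 (E)-enal
Product: 20 (Z)-α-iodo enal
Conditions: I2, K2CO3, 4-(dimethylamino)pyridine (20 mol %), THF/H2O (1:1), rt
Reagents that add atoms: iodine, [I][I]
Why: Nucleophile-catalysed α-iodination of an enal (conjugate addition of the pyridine, iodination of the enolate, elimination) puts iodine on C4 in the only remaining position, cis to C6.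

Step 13
Reactants: 20 (Z)-α-iodo enal; 21 tributyl(vinyl)stannane
Product: 22 2-formyl diene (vinylsilane)
Conditions: 21, Pd2(dba)3 (3 mol %), AsPh3 (24 mol %), CuI (10 mol %), NMP, rt
Reagents that add atoms: none
Why: Stille coupling of the activated α-iodoenal under ligand-accelerated conditions at room temperature proceeds with retention, so the vinyl group C3=C2 ends cis to C6; the vinylsilane is inert to zerovalent palladium.

Step 14
Reactants: 22 2-formyl diene (vinylsilane)
Product: 23 alkenyl iodide dienal
Conditions: N-iodosuccinimide, MeCN/ClCH2CN (4:1), 0 °C, dark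
Reagents that add atoms: N-iodosuccinimide, O=C1CCC(=O)N1I
Why: Ipso-iododesilylation of the trisubstituted vinylsilane goes with retention through a β-silyl cation and gives the C1 iodide cis to C9; at this stage the diene is deactivated towards iodonium by its formyl group, which is why the exchange is placed here.

Step 15
Reactants: 23 alkenyl iodide dienal
Product: 24 iodo-diene dioxolane (open-chain precursor)
Conditions: (Me3SiOCH2)2, Me3SiOTf (5 mol %), CH2Cl2, −78 °C; pyridine
Reagents that add atoms: 1,2-bis(trimethylsilyloxy)ethane, C[Si](C)(C)OCCO[Si](C)(C)C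
Why: Noyori acetalisation at low temperature masks the C15 aldehyde at its final oxidation level so that it survives borane, aqueous base and enolate chemistry; no double-bond migration occurs under these kinetic conditions.

Step 16
Reactants: 24 iodo-diene dioxolane
Product: 26 ten-membered trans-fused lactone, via B-alkyl-9-BBN borane 25 (not isolated)
Conditions: 9-BBN (1.6 equiv), THF, 0 °C to rt; then syringe-pump addition to Pd(dppf)Cl2 (15 mol %), AsPh3 (30 mol %), Cs2CO3 (3 equiv), DMF/THF/H2O, 50 °C, final 2 mM
Reagents that add atoms: none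
Why: Mechanism: 9-BBN adds syn and anti-Markovnikov to the only monosubstituted alkene, C2=C3, giving the primary homoallylic borane 25; zerovalent palladium formed from Pd(dppf)Cl2 inserts into the C1–I bond with retention, base turns the borane into a borate that transfers C2 to palladium, and sp2–sp3 reductive elimination forms C1–C2. The closest known reaction type is the B-alkyl Suzuki–Miyaura macrocyclisation run directly after in situ hydroboration. The ten-membered carbocycle closes by intramolecular transmetalation to an eleven-membered palladacycle followed by reductive elimination, and slow addition of 25 keeps its concentration low enough to disfavour oligomerisation. No stereocentre is created; C6, C7 and C8 are spectators. The step needs hydroboration of the terminal vinyl group in preference to the two trisubstituted alkenes, the iodoalkene and the lactone, which the bulk of 9-BBN and its stoichiometry secure. It also needs retention of the C1=C10 geometry, which is inherent in oxidative addition and reductive elimination at an alkenyl–palladium bond. The trans lactone and the C4=C5 alkene with C3 cis to C6 turn both chain ends to the same side, and the wide bite angle of dppf favours reductive elimination over β-hydride elimination of the alkylpalladium.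

Step 17
Reactants: 26 ten-membered trans-fused lactone
Product: 29 α-methylene lactone, via Mannich base 27 (not isolated), via trimethylammonium iodide 28 (not isolated)
Conditions: LiN(iPr)2, THF, −78 °C; [Me2N=CH2]I, −78 to 0 °C; MeI, MeOH, rt; DBU, CH2Cl2, rt
Reagents that add atoms: N,N-dimethylmethyleneiminium iodide (Eschenmoser's salt), C=[N+](C)C.[I-]
Why: The kinetic lactone enolate is aminomethylated (Mannich reaction with an iminium salt), the amine is quaternised and the ammonium salt eliminates to the exocyclic methylene; C7 cannot epimerise and the C11 centre formed in 27 is destroyed again.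

Step 18
Reactants: 29 α-methylene lactone
Product: 30 C8,C14 diol
Conditions: HF·pyridine, pyridine, THF, 0 °C to rt
Reagents that add atoms: none
Why: Acidic fluoride cleaves both silyl ethers without forming an alkoxide that could add to the methylene lactone or translactonise onto C12; the dioxolane is stable to anhydrous buffered HF·pyridine.

Step 19
Reactants: 30 C8,C14 diol
Product: 31 C14 monoacetate
Conditions: Ac2O (1.1 equiv), 2,4,6-collidine, CH2Cl2, −20 °C
Reagents that add atoms: acetic anhydride, CC(=O)OC(C)=O
Why: Steric differentiation: the primary allylic C14 hydroxyl is acetylated at low temperature with a weak base while the hindered secondary C8 hydroxyl next to the ring fusion is left.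

Step 20
Reactants: 32 ethyl 2-(hydroxymethyl)acrylate
Product: 33 ethyl 2-(TBSO-methyl)acrylate
Conditions: TBSCl, imidazole, DMF, 0 °C to rt
Reagents that add atoms: tert-butyl(chloro)dimethylsilane, CC(C)(C)[Si](C)(C)Cl
Why: Standard silylation of a primary alcohol; the silyl ether prevents self-condensation in the later esterification.

Step 21
Reactants: 33 ethyl 2-(TBSO-methyl)acrylate
Product: 34 2-(TBSO-methyl)acrylic acid
Conditions: LiOH, THF/H2O, 0 °C; 1 M HCl to pH 3
Reagents that add atoms: lithium hydroxide, [Li+].[OH-]
Why: Saponification of an unhindered ethyl ester at 0 °C; the primary TBS ether survives hydroxide and brief, cold acidification.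

Step 22
Reactants: 31 C14 monoacetate; 34 2-(TBSO-methyl)acrylic acid
Product: 35 C8 ester
Conditions: DCC, 4-(dimethylamino)pyridine (20 mol %), CH2Cl2, 0 °C to rt
Reagents that add atoms: none
Why: Steglich esterification of the only free hydroxyl; carbodiimide activation under neutral conditions avoids base-induced translactonisation and acetate migration.

Step 23
Reactants: 35 C8 ester
Product: 36 target
Conditions: 1 M HCl, THF, 0 °C to rt
Reagents that add atoms: water, O
Why: Dilute aqueous acid hydrolyses the conjugated dioxolane to the enal and cleaves the primary TBS ether, while the acetate, the acrylate ester and the methylene lactone are stable; no stereocentre is touched.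

## Compound list

CIP letters at C6 and C7 change along the route only because substituent priorities change; no centre is inverted. Descriptors in brackets use the target numbering.

1 | 3-(trimethylsilyl)prop-2-yn-1-ol | C[Si](C)(C)C#CCO | starting material
2 | (1,3-dioxolan-2-ylmethyl)magnesium bromide | Br[Mg]CC1OCCO1 | starting material
3 | 4-(1,3-dioxolan-2-ylmethyl)-3-(trimethylsilyl)-2,5-dihydro-1,2-oxamagnesole (chelated alkenylmagnesium alkoxide, Mg on C1 cis to the CH2O arm) | C[Si](C)(C)C1=C(CC2OCCO2)CO[Mg]1 | intermediate
4 | (E)-2-(1,3-dioxolan-2-ylmethyl)-3-(trimethylsilyl)prop-2-en-1-ol (Si cis to C9) | C[Si](C)(C)/C=C(CO)\CC1OCCO1 | intermediate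
5 | (E)-tert-butyl{[2-(1,3-dioxolan-2-ylmethyl)-3-(trimethylsilyl)prop-2-en-1-yl]oxy}diphenylsilane | C[Si](C)(C)/C=C(CO[Si](c1ccccc1)(c1ccccc1)C(C)(C)C)\CC1OCCO1 | intermediate
6 | propane-1,3-dithiol | SCCCS | starting material
7 | (E)-tert-butyl{[2-(1,3-dithian-2-ylmethyl)-3-(trimethylsilyl)prop-2-en-1-yl]oxy}diphenylsilane | C[Si](C)(C)/C=C(CO[Si](c1ccccc1)(c1ccccc1)C(C)(C)C)\CC1SCCCS1 | intermediate
8 | (S)-5-(hydroxymethyl)furan-2(5H)-one | O=C1C=C[C@@H](CO)O1 | starting material
9 | (S)-5-{[(tert-butyldimethylsilyl)oxy]methyl}furan-2(5H)-one | O=C1C=C[C@@H](CO[Si](C)(C)C(C)(C)C)O1 | intermediate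
10 | 2-lithio derivative of 7 (lithium on the dithiane carbon C8) | C[Si](C)(C)/C=C(CO[Si](c1ccccc1)(c1ccccc1)C(C)(C)C)\CC1([Li])SCCCS1 | intermediate
11 | lithium enolate of 12 (C11=C12–OLi; 6S,7S) | C[Si](C)(C)/C=C(CO[Si](c1ccccc1)(c1ccccc1)C(C)(C)C)\CC2(SCCCS2)[C@H]1C=C(O[Li])O[C@@H]1CO[Si](C)(C)C(C)(C)C | intermediate
12 | (4S,5S)-5-(TBSOCH2)-4-{2-[(E)-2-(TBDPSOCH2)-3-(trimethylsilyl)prop-2-en-1-yl]-1,3-dithian-2-yl}dihydrofuran-2(3H)-one (4,5-trans; 6S,7S) | C[Si](C)(C)/C=C(CO[Si](c1ccccc1)(c1ccccc1)C(C)(C)C)\CC2(SCCCS2)[C@H]1CC(=O)O[C@@H]1CO[Si](C)(C)C(C)(C)C | intermediate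
13 | (4S,5S)-5-(TBSOCH2)-4-[(E)-3-(TBDPSOCH2)-4-(trimethylsilyl)but-3-enoyl]dihydrofuran-2(3H)-one (6S,7S) | C[Si](C)(C)/C=C(CO[Si](c1ccccc1)(c1ccccc1)C(C)(C)C)\CC(=O)[C@H]1CC(=O)O[C@@H]1CO[Si](C)(C)C(C)(C)C | intermediate
14 | (4R,5S)-5-(TBSOCH2)-4-[(1S,3E)-1-hydroxy-3-(TBDPSOCH2)-4-(trimethylsilyl)but-3-en-1-yl]dihydrofuran-2(3H)-one (6S,7R,8S) | C[Si](C)(C)/C=C(CO[Si](c1ccccc1)(c1ccccc1)C(C)(C)C)\C[C@H](O)[C@H]1CC(=O)O[C@@H]1CO[Si](C)(C)C(C)(C)C | intermediate
15 | (4S,5S)-5-(TBSOCH2)-4-[(1S,3E)-1-(TBSO)-3-(TBDPSOCH2)-4-(trimethylsilyl)but-3-en-1-yl]dihydrofuran-2(3H)-one (6S,7S,8S) | C[Si](C)(C)/C=C(CO[Si](c1ccccc1)(c1ccccc1)C(C)(C)C)\C[C@H](O[Si](C)(C)C(C)(C)C)[C@H]1CC(=O)O[C@@H]1CO[Si](C)(C)C(C)(C)C | intermediate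
16 | (4S,5S)-5-(hydroxymethyl)-4-[(1S,3E)-1-(TBSO)-3-(TBDPSOCH2)-4-(trimethylsilyl)but-3-en-1-yl]dihydrofuran-2(3H)-one (6S,7S,8S) | C[Si](C)(C)/C=C(CO[Si](c1ccccc1)(c1ccccc1)C(C)(C)C)\C[C@H](O[Si](C)(C)C(C)(C)C)[C@H]1CC(=O)O[C@@H]1CO | intermediate
17 | (2S,3S)-3-[(1S,3E)-1-(TBSO)-3-(TBDPSOCH2)-4-(trimethylsilyl)but-3-en-1-yl]-5-oxotetrahydrofuran-2-carbaldehyde (6S,7S,8S) | C[Si](C)(C)/C=C(CO[Si](c1ccccc1)(c1ccccc1)C(C)(C)C)\C[C@H](O[Si](C)(C)C(C)(C)C)[C@H]1CC(=O)O[C@@H]1C=O | intermediate
18 | (triphenylphosphoranylidene)acetaldehyde | O=CC=P(c1ccccc1)(c1ccccc1)c1ccccc1 | starting material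
19 | (E)-3-{(2R,3S)-3-[(1S,3E)-1-(TBSO)-3-(TBDPSOCH2)-4-(trimethylsilyl)but-3-en-1-yl]-5-oxotetrahydrofuran-2-yl}prop-2-enal (6R,7S,8S) | C[Si](C)(C)/C=C(CO[Si](c1ccccc1)(c1ccccc1)C(C)(C)C)\C[C@H](O[Si](C)(C)C(C)(C)C)[C@H]1CC(=O)O[C@@H]1/C=C/C=O | intermediate
20 | (Z)-2-iodo-3-{(2S,3S)-3-[(1S,3E)-1-(TBSO)-3-(TBDPSOCH2)-4-(trimethylsilyl)but-3-en-1-yl]-5-oxotetrahydrofuran-2-yl}prop-2-enal (iodine cis to C6; 6S,7S,8S) | C[Si](C)(C)/C=C(CO[Si](c1ccccc1)(c1ccccc1)C(C)(C)C)\C[C@H](O[Si](C)(C)C(C)(C)C)[C@H]1CC(=O)O[C@@H]1/C=C(C=O)\I | intermediate
21 | tributyl(vinyl)stannane | C=C[Sn](CCCC)(CCCC)CCCC | starting material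
22 | (E)-2-({(2R,3S)-3-[(1S,3E)-1-(TBSO)-3-(TBDPSOCH2)-4-(trimethylsilyl)but-3-en-1-yl]-5-oxotetrahydrofuran-2-yl}methylidene)but-3-enal (vinyl cis to C6, formyl trans; 6R,7S,8S) | C[Si](C)(C)/C=C(CO[Si](c1ccccc1)(c1ccccc1)C(C)(C)C)\C[C@H](O[Si](C)(C)C(C)(C)C)[C@H]1CC(=O)O[C@@H]1/C=C(C=O)\C=C | intermediate
23 | (E)-2-({(2R,3S)-3-[(1S,3E)-1-(TBSO)-3-(TBDPSOCH2)-4-iodobut-3-en-1-yl]-5-oxotetrahydrofuran-2-yl}methylidene)but-3-enal (iodine cis to C9; 6R,7S,8S) | I/C=C(CO[Si](c1ccccc1)(c1ccccc1)C(C)(C)C)\C[C@H](O[Si](C)(C)C(C)(C)C)[C@H]1CC(=O)O[C@@H]1/C=C(C=O)\C=C | intermediate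
24 | (4S,5R)-4-[(1S,3E)-1-(TBSO)-3-(TBDPSOCH2)-4-iodobut-3-en-1-yl]-5-[(E)-2-(1,3-dioxolan-2-yl)buta-1,3-dien-1-yl]dihydrofuran-2(3H)-one (open-chain precursor; 6R,7S,8S) | I/C=C(CO[Si](c1ccccc1)(c1ccccc1)C(C)(C)C)\C[C@H](O[Si](C)(C)C(C)(C)C)[C@H]1CC(=O)O[C@@H]1/C=C(C2OCCO2)\C=C | intermediate
25 | 24 in which the C2=C3 vinyl group has become CH2CH2–B(9-borabicyclo[3.3.1]nonan-9-yl), boron on C2 (6R,7S,8S) | I/C=C(CO[Si](c1ccccc1)(c1ccccc1)C(C)(C)C)\C[C@H](O[Si](C)(C)C(C)(C)C)[C@H]1CC(=O)O[C@@H]1/C=C(C2OCCO2)\CCB2C3CCCC2CCC3 | intermediate
26 | (1(10)E,4E,6R,7S,8S)-8-(TBSO)-14-(TBDPSO)-15,15-(ethylenedioxy)germacra-1(10),4-dien-12,6-olide (both ring alkenes cis in the ring, trans lactone, C11 is CH2) | O=C1C[C@H]2[C@H](O1)/C=C(C3OCCO3)\CC/C=C(CO[Si](c3ccccc3)(c3ccccc3)C(C)(C)C)\C[C@@H]2O[Si](C)(C)C(C)(C)C | intermediate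
27 | 26 carrying a dimethylaminomethyl group on C11 (C11 configuration open; 6R,7S,8S) | O=C1C(CN(C)C)[C@H]2[C@H](O1)/C=C(C3OCCO3)\CC/C=C(CO[Si](c3ccccc3)(c3ccccc3)C(C)(C)C)\C[C@@H]2O[Si](C)(C)C(C)(C)C | intermediate
28 | N-methyl quaternary ammonium iodide of 27 | O=C1C(C[N+](C)(C)C)[C@H]2[C@H](O1)/C=C(C3OCCO3)\CC/C=C(CO[Si](c3ccccc3)(c3ccccc3)C(C)(C)C)\C[C@@H]2O[Si](C)(C)C(C)(C)C.[I-] | intermediate
29 | (1(10)E,4E,6R,7S,8S)-8-(TBSO)-14-(TBDPSO)-15,15-(ethylenedioxy)germacra-1(10),4,11(13)-trien-12,6-olide | O=C1C(=C)[C@H]2[C@H](O1)/C=C(C3OCCO3)\CC/C=C(CO[Si](c3ccccc3)(c3ccccc3)C(C)(C)C)\C[C@@H]2O[Si](C)(C)C(C)(C)C | intermediate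
30 | (1(10)E,4E,6R,7R,8S)-8,14-dihydroxy-15,15-(ethylenedioxy)germacra-1(10),4,11(13)-trien-12,6-olide | O=C1C(=C)[C@H]2[C@H](O1)/C=C(C3OCCO3)\CC/C=C(CO)\C[C@@H]2O | intermediate
31 | (1(10)E,4E,6R,7R,8S)-14-acetoxy-8-hydroxy-15,15-(ethylenedioxy)germacra-1(10),4,11(13)-trien-12,6-olide | O=C1C(=C)[C@H]2[C@H](O1)/C=C(C3OCCO3)\CC/C=C(COC(C)=O)\C[C@@H]2O | intermediate
32 | ethyl 2-(hydroxymethyl)acrylate | C=C(CO)C(=O)OCC | starting material
33 | ethyl 2-{[(tert-butyldimethylsilyl)oxy]methyl}acrylate | C=C(CO[Si](C)(C)C(C)(C)C)C(=O)OCC | intermediate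
34 | 2-{[(tert-butyldimethylsilyl)oxy]methyl}acrylic acid | C=C(CO[Si](C)(C)C(C)(C)C)C(=O)O | intermediate
35 | (1(10)E,4E,6R,7R,8S)-14-acetoxy-8-{[2-(TBSOCH2)acryloyl]oxy}-15,15-(ethylenedioxy)germacra-1(10),4,11(13)-trien-12,6-olide | O=C1C(=C)[C@H]2[C@H](O1)/C=C(C3OCCO3)\CC/C=C(COC(C)=O)\C[C@@H]2OC(=O)C(=C)CO[Si](C)(C)C(C)(C)C | intermediate
36 | (1(10)E,4E,6R,7R,8S)-14-acetoxy-8-{[2-(hydroxymethyl)acryloyl]oxy}-15-oxogermacra-1(10),4,11(13)-trien-12,6-olide (CNP0198933.2) | C=C(CO)C(=O)O[C@H]1C/C(COC(C)=O)=C\CC/C(C=O)=C\[C@H]2OC(=O)C(=C)[C@H]12 | target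

## Step count and least certain steps

Total step count: 23. Longest linear sequence: 20 steps (steps 1, 2, 3, 5–19, 22, 23).

**Step 16 (key step).** The most likely failure is that intermolecular coupling and protodeboronation of 25 outrun the intramolecular transmetalation, because the palladacycle leading to a strained ten-membered diene forms slowly. Slow hydride transfer from surplus borane to the lactone is a second drain.
Fallback (sets out from 24, returns at 26): hydroborate as before but work up with NaBO3 to the primary C2 alcohol F1. Convert it into the primary iodide F2 with I2, PPh3 and imidazole. Zinc dust with LiCl inserts into the alkyl C–I bond only and gives the alkylzinc iodide F3. An intramolecular Negishi coupling (Pd2(dba)3, a biaryl phosphine, high dilution) then closes C1–C2 to 26. This replaces the borane by a more nucleophilic organozinc that needs no base.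

**Step 7.** The likely failure is poor facial selectivity. The ketone's own Felkin-type preference, with the C6-bearing ring bond anti to the incoming hydride, leads to the C8 epimer and works against the catalyst. Enolisation towards C9 would in addition move the C1=C10 alkene into conjugation.
Fallback (sets out from 13, returns at 14): reduce 13 under substrate control with LiBH(s-Bu)3 at −78 °C to the 8-epimeric alcohol F4. Invert it by a Mitsunobu reaction with chloroacetic acid (PPh3, diisopropyl azodicarboxylate) to the chloroacetate F5. Remove the chloroacetyl group with thiourea and NaHCO3 in ethanol, under near-neutral conditions that do not translactonise, to reach 14.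

**Step 1.** The likely failure is stalled conversion: the β-alkoxy Grignard reagent is a sluggish carbometalating agent and decomposes by β-elimination when warmed.
Fallback (sets out from 1, returns at 7): vinylmagnesium bromide with CuI adds in the same anti sense and gives the silyl dienol F6. Silylation gives the TBDPS ether F7. 9-BBN then NaBO3 converts its terminal vinyl group into the primary alcohol F8. Dess–Martin oxidation gives the aldehyde F9, which is used at once. Thioacetalisation with 6 and BF3·OEt2 gives 7.

**Step 14.** The likely failure is loss of chemoselectivity: iodonium attack on the diene competes with ipso-substitution at silicon, or traces of acid isomerise the enal.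
Fallback (sets out from 20, returns at 24): acetalise 20 first to the iodo dioxolane F10. A palladium-catalysed reductive carbonylation (Pd(PPh3)4, CO, Bu3SnH) puts a formyl group on C4 cis to C6 and gives F11. Iododesilylation, now with no diene present, gives the alkenyl iodide F12. Wittig methylenation with Ph3P=CH2 gives 24.

## Further compounds

F1 | step 16 | 24 with the C2=C3 vinyl group converted into CH2CH2OH (hydroxyl on C2) | I/C=C(CO[Si](c1ccccc1)(c1ccccc1)C(C)(C)C)\C[C@H](O[Si](C)(C)C(C)(C)C)[C@H]1CC(=O)O[C@@H]1/C=C(C2OCCO2)\CCO
F2 | step 16 | primary C2 iodide of F1 | I/C=C(CO[Si](c1ccccc1)(c1ccccc1)C(C)(C)C)\C[C@H](O[Si](C)(C)C(C)(C)C)[C@H]1CC(=O)O[C@@H]1/C=C(C2OCCO2)\CCI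
F3 | step 16 | alkylzinc iodide from F2 (zinc on C2) | I/C=C(CO[Si](c1ccccc1)(c1ccccc1)C(C)(C)C)\C[C@H](O[Si](C)(C)C(C)(C)C)[C@H]1CC(=O)O[C@@H]1/C=C(C2OCCO2)\CC[Zn]I
F4 | step 7 | C8 epimer of 14 | C[Si](C)(C)/C=C(CO[Si](c1ccccc1)(c1ccccc1)C(C)(C)C)\C[C@@H](O)[C@H]1CC(=O)O[C@@H]1CO[Si](C)(C)C(C)(C)C
F5 | step 7 | chloroacetate of 14 (C8 configured as in 14) | C[Si](C)(C)/C=C(CO[Si](c1ccccc1)(c1ccccc1)C(C)(C)C)\C[C@H](OC(=O)CCl)[C@H]1CC(=O)O[C@@H]1CO[Si](C)(C)C(C)(C)C
F6 | step 1 | (E)-2-[(trimethylsilyl)methylidene]but-3-en-1-ol (Si cis to vinyl) | C[Si](C)(C)/C=C(CO)\C=C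
F7 | step 1 | TBDPS ether of F6 | C[Si](C)(C)/C=C(CO[Si](c1ccccc1)(c1ccccc1)C(C)(C)C)\C=C
F8 | step 1 | (E)-3-(TBDPSOCH2)-4-(trimethylsilyl)but-3-en-1-ol | C[Si](C)(C)/C=C(CO[Si](c1ccccc1)(c1ccccc1)C(C)(C)C)\CCO
F9 | step 1 | (E)-3-(TBDPSOCH2)-4-(trimethylsilyl)but-3-enal | C[Si](C)(C)/C=C(CO[Si](c1ccccc1)(c1ccccc1)C(C)(C)C)\CC=O
F10 | step 14 | 1,3-dioxolane of 20 (iodine on C4 cis to C6) | C[Si](C)(C)/C=C(CO[Si](c1ccccc1)(c1ccccc1)C(C)(C)C)\C[C@H](O[Si](C)(C)C(C)(C)C)[C@H]1CC(=O)O[C@@H]1/C=C(C2OCCO2)\I
F11 | step 14 | F10 with the iodine replaced by a formyl group (C3 aldehyde cis to C6) | C[Si](C)(C)/C=C(CO[Si](c1ccccc1)(c1ccccc1)C(C)(C)C)\C[C@H](O[Si](C)(C)C(C)(C)C)[C@H]1CC(=O)O[C@@H]1/C=C(C2OCCO2)\C=O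
F12 | step 14 | F11 with the trimethylsilyl group replaced by iodine | I/C=C(CO[Si](c1ccccc1)(c1ccccc1)C(C)(C)C)\C[C@H](O[Si](C)(C)C(C)(C)C)[C@H]1CC(=O)O[C@@H]1/C=C(C2OCCO2)\C=O
A1 | alternative 1 | (2Z,6Z)-3,7-dimethylcyclodeca-2,6-dien-1-one | O=C1/C=C(C)\CC/C=C(C)\CCC1
A2 | alternative 2 | (2Z,6E,9S)-9-[(tert-butyldimethylsilyl)oxy]-7-(hydroxymethyl)-3-methylcyclodeca-2,6-dien-1-one | O=C1/C=C(C)\CC/C=C(CO)\C[C@H](O[Si](C)(C)C(C)(C)C)C1
A3 | alternative 3 | target with the side-chain hydroxyl as its tert-butyldimethylsilyl ether | C=C(CO[Si](C)(C)C(C)(C)C)C(=O)O[C@H]1C/C(COC(C)=O)=C\CC/C(C=O)=C\[C@H]2OC(=O)C(=C)[C@H]12
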